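## Plan

1. The target is an achiral, symmetric dibenzyl ether. The first cut, at the central CH2–O–CH2 unit, gives two copies of one benzylic bromide. Each copy holds an outer ring A (2,3-dibromo-4,5-dihydroxyphenyl) and an inner ring B.
2. Enabling feature: ring B carries its two benzylic carbons on neighbouring atoms, B1 (CH2O) and B2 (CH2–ring A), followed by B3 (Br), B4 and B5 (OH) and B6 (H). Tying the B1 oxygen temporarily to the diarylmethane carbon turns each half into a 1-arylphthalan. Its benzene ring is then a 1,6-diyne (B6, B1, B2, B3) plus a symmetric two-carbon alkyne (B4, B5).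
3. The second cut removes B1–B2, B3–B4 and B5–B6 in a retro-(2+2+2) sense. Silicon on the diyne terminus stands for the B3 bromine, and two borons on the alkyne stand for the B4 and B5 oxygens.
4. Forward order: ring A comes from 5-bromovanillin, and acetylide addition and O-propargylation join the chain. Ring B and the dihydrofuran ring then arise together in the cobalt step. After that come C–B to C–O, C–Si to C–Br, hydride opening of the temporary C–O bond, demethylation, acetate masking, silver-mediated ether union and deacetylation.
5. Stereochemistry: the target has no stereocentre. The only sp3 stereocentre on the way (the carbinol carbon, later C1 of the phthalan) is carried as a racemate and is erased when hydride replaces its oxygen.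

Key step: step 5

Assumption: 5-bromovanillin and bis(pinacolatoboryl)acetylene are taken as catalogue compounds, and every intermediate with the carbinol/phthalan C1 centre is racemic.

## Route

Step 1
Reactants: 1 5-bromovanillin (5-bromo-4-hydroxy-3-methoxybenzaldehyde)
Product: 2 2,3-dibromo-4-hydroxy-5-methoxybenzaldehyde (5,6-dibromovanillin)
Conditions: Br2 (1.2 equiv), Fe powder (cat.), AcOH, rt
Reagents that add atoms: bromine, BrBr
Why: Electrophilic aromatic bromination, in which the methoxy group directs the second bromine to its free para position next to the first bromine, the established access to 5,6-dibromovanillin.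

Step 2
Reactants: 2 2,3-dibromo-4-hydroxy-5-methoxybenzaldehyde
Product: 3 2,3-dibromo-4,5-dimethoxybenzaldehyde
Conditions: MeI, K2CO3, DMF, rt
Reagents that add atoms: iodomethane, CI
Why: Williamson O-methylation of an acidic phenol with a small electrophile, under conditions to which the aldehyde and the aryl bromides are inert.

Step 3
Reactants: 3 2,3-dibromo-4,5-dimethoxybenzaldehyde; 4 trimethylsilylacetylene
Product: 6 rac-1-(2,3-dibromo-4,5-dimethoxyphenyl)-3-(trimethylsilyl)prop-2-yn-1-ol, via lithium trimethylsilylacetylide 5 (not isolated)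
Conditions: 4 (1.3 equiv), n-BuLi (1.2 equiv), THF, −78 °C; then 3, −78 °C; then aq. NH4Cl
Reagents that add atoms: none
Why: 1,2-Addition of a lithium acetylide to an aromatic aldehyde, in which the slight excess of 4 consumes all n-BuLi so that no bromine–lithium exchange can occur, and the carbinol centre forms as a racemate because nothing chiral is present.

Step 4
Reactants: 6 rac-1-(2,3-dibromo-4,5-dimethoxyphenyl)-3-(trimethylsilyl)prop-2-yn-1-ol; 7 propargyl bromide
Product: 9 rac-[3-(2,3-dibromo-4,5-dimethoxyphenyl)-3-(prop-2-yn-1-yloxy)prop-1-yn-1-yl]trimethylsilane, via sodium alkoxide 8 (not isolated)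
Conditions: NaH, THF, 0 °C; then 7, n-Bu4NI (cat.), 0 °C → rt
Reagents that add atoms: none
Why: Williamson etherification of a propargylic alkoxide with a reactive primary bromide, the standard entry to unsymmetrical oxygen-tethered 1,6-diynes, run in aprotic THF at low temperature so that the C–Si bond stays and no alkyne-to-allene shift sets in.

Step 5
Reactants: 9 rac-[3-(2,3-dibromo-4,5-dimethoxyphenyl)-3-(prop-2-yn-1-yloxy)prop-1-yn-1-yl]trimethylsilane; 10 bis(pinacolatoboryl)acetylene
Product: 11 rac-1-(2,3-dibromo-4,5-dimethoxyphenyl)-5,6-bis(pinacolatoboryl)-7-(trimethylsilyl)-1,3-dihydroisobenzofuran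
Conditions: CpCo(CO)2 (20 mol %), 10 (2.5 equiv), xylenes, reflux, hν (visible lamp), 9 and catalyst added by syringe pump over 10 h, Ar
Reagents that add atoms: none
Why: Heat and light strip CO from CpCo(CO)2, the two tethered alkynes of 9 bind to monovalent cobalt and couple oxidatively to a cobaltacyclopentadiene of trivalent cobalt (B1–B2 forms), then 10 coordinates and inserts, and reductive elimination forms B3–B4 and B5–B6 and returns the CpCo fragment. The closest known chemistry is the cobalt-mediated (2+2+2) cycloaddition of 1,6-diynes with alkynylboronates, supported by the cobalt cyclotrimerisation of diborylacetylenes. The five-membered dihydrofuran ring closes in the oxidative coupling, because the C–O–C tether holds both alkynes on one metal, and the six-membered ring B closes in the final reductive elimination. No stereocentre is created, since C1 of the phthalan is the spectator carbinol carbon of racemic 9. The step needs cross-addition to win over diyne self-reaction and over collapse of the metallacycle, which is served by keeping 9 dilute through slow addition into an excess of 10, an alkyne that self-trimerises only slowly; there is no regiochemical question, because 10 is symmetric and the tether decides that the silylated terminus becomes B3 and the terminal CH becomes B6. Aryl bromides, methyl ethers and the C–Si and C–B bonds should be inert to the CpCo fragment.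

Step 6
Reactants: 11 rac-1-(2,3-dibromo-4,5-dimethoxyphenyl)-5,6-bis(pinacolatoboryl)-7-(trimethylsilyl)-1,3-dihydroisobenzofuran
Product: 12 rac-1-(2,3-dibromo-4,5-dimethoxyphenyl)-7-(trimethylsilyl)-1,3-dihydroisobenzofuran-5,6-diol
Conditions: NaBO3·4H2O (6 equiv), THF–H2O, rt, Ar; then aq. NH4Cl
Reagents that add atoms: sodium perborate NaBO3, [Na+].[O-]OB=O
Why: Oxidative ipso-hydroxylation of arylboronic esters (peroxide attack at boron, 1,2-aryl shift, hydrolysis), with perborate as a mild buffered peroxide source that should leave the aryl silane, the aryl bromides and the benzylic ether alone and limit over-oxidation of the catechol.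

Step 7
Reactants: 12 rac-1-(2,3-dibromo-4,5-dimethoxyphenyl)-7-(trimethylsilyl)-1,3-dihydroisobenzofuran-5,6-diol
Product: 13 rac-1-(2,3-dibromo-4,5-dimethoxyphenyl)-5,6-dimethoxy-7-(trimethylsilyl)-1,3-dihydroisobenzofuran
Conditions: MeI (4 equiv), K2CO3, DMF, rt, Ar
Reagents that add atoms: iodomethane, CI
Why: Double Williamson O-methylation, in which the small electrophile still reaches the phenoxide next to silicon and the exclusion of air protects the catechol until both oxygens are capped.

Step 8
Reactants: 13 rac-1-(2,3-dibromo-4,5-dimethoxyphenyl)-5,6-dimethoxy-7-(trimethylsilyl)-1,3-dihydroisobenzofuran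
Product: 14 rac-7-bromo-1-(2,3-dibromo-4,5-dimethoxyphenyl)-5,6-dimethoxy-1,3-dihydroisobenzofuran
Conditions: NBS (1.0 equiv), MeCN, 0 °C → rt, dark; aqueous work-up
Reagents that add atoms: N-bromosuccinimide, O=C1CCC(=O)N1Br
Why: Electrophilic ipso-bromodesilylation, in which beta-silicon stabilisation of the arenium ion and relief of strain at crowded C7 should let C–Si outrun the C4–H position and the deactivated ring A, while the polar medium and darkness suppress radical attack at the benzylic ether C–H bonds and no acidic silyl halide is released.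

Step 9
Reactants: 14 rac-7-bromo-1-(2,3-dibromo-4,5-dimethoxyphenyl)-5,6-dimethoxy-1,3-dihydroisobenzofuran
Product: 15 [3-bromo-2-(2,3-dibromo-4,5-dimethoxybenzyl)-4,5-dimethoxyphenyl]methanol
Conditions: Et3SiH (1.1 equiv), BF3·OEt2 (1.5 equiv), CH2Cl2, −40 → 0 °C; then H2O
Reagents that add atoms: none
Why: Ionic hydrogenation of a benzhydryl ether, in which only the C1–O bond can leave a diarylmethyl cation with a para methoxy group on each ring, whereas C3–O would leave a primary cation; the silane traps the cation irreversibly, erasing the racemic centre, and one equivalent of silane at low temperature spares the new primary benzylic oxygen, whose para methoxy group is twisted out of conjugation between Br and OMe.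

Step 10
Reactants: 15 [3-bromo-2-(2,3-dibromo-4,5-dimethoxybenzyl)-4,5-dimethoxyphenyl]methanol
Product: 16 3-bromo-5-(bromomethyl)-4-(2,3-dibromo-4,5-dihydroxybenzyl)benzene-1,2-diol
Conditions: BBr3 (8 equiv), CH2Cl2, −78 °C → rt; then ice–water, rapid extraction
Reagents that add atoms: boron tribromide, BrB(Br)Br
Why: BBr3 cleavage of the four aryl methyl ethers, with the usual simultaneous conversion of an oxygenated benzylic alcohol into its bromide, a combination well known for bromophenol diarylmethanes and harmless to aryl bromides and the CH2 bridge.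

Step 11
Reactants: 16 3-bromo-5-(bromomethyl)-4-(2,3-dibromo-4,5-dihydroxybenzyl)benzene-1,2-diol
Product: 17 3-bromo-5-(bromomethyl)-4-(4,5-diacetoxy-2,3-dibromobenzyl)-1,2-phenylene diacetate
Conditions: AcBr (excess), AcOH–CH2Cl2, rt → 40 °C
Reagents that add atoms: acetyl bromide, CC(=O)Br
Why: Base-free O-acetylation of phenols with acetyl bromide (the derivatisation known from lignin analysis), which avoids the para-quinone methide that any amine base would release from a 4-hydroxybenzyl bromide, while the HBr formed returns any hydrolysed benzylic position to the bromide.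

Step 12
Reactants: 17 3-bromo-5-(bromomethyl)-4-(4,5-diacetoxy-2,3-dibromobenzyl)-1,2-phenylene diacetate (two molecules)
Product: 18 bis[4,5-diacetoxy-3-bromo-2-(4,5-diacetoxy-2,3-dibromobenzyl)benzyl] ether
Conditions: Ag2O (1.0 equiv), 4 Å MS, CH2Cl2, dark, rt → 40 °C
Reagents that add atoms: Ag2O (disilver oxide), [Ag+].[Ag+].[O-2]
Why: Silver-assisted Williamson-type synthesis of a symmetric dibenzyl ether, in which Ag2O abstracts bromide and supplies the oxygen, the first-formed silver alkoxide captures a second activated bromide, and the near-neutral medium should leave the aryl acetates in place while these keep both rings too electron-poor for Friedel–Crafts side reactions.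

Step 13
Reactants: 18 bis[4,5-diacetoxy-3-bromo-2-(4,5-diacetoxy-2,3-dibromobenzyl)benzyl] ether
Product: 19 bis[3-bromo-2-(2,3-dibromo-4,5-dihydroxybenzyl)-4,5-dihydroxybenzyl] ether (CNP0255526.0)
Conditions: N2H4·H2O (12 equiv), degassed THF, 0 °C, Ar; then aq. citric acid to pH 5
Reagents that add atoms: none
Why: Hydrazinolysis of aryl acetates (acyl transfer to an alpha-effect nucleophile), chosen because it is fast at 0 °C, free of acid and of alcohol solvent so that the solvolysis-prone 4-hydroxybenzyl ether is not exchanged, and reducing enough to shield the four catechols from air oxidation.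

## Compound list

1 | 5-bromovanillin | COc1cc(C=O)cc(Br)c1O | starting material
2 | 2,3-dibromo-4-hydroxy-5-methoxybenzaldehyde | COc1cc(C=O)c(Br)c(Br)c1O | intermediate
3 | 2,3-dibromo-4,5-dimethoxybenzaldehyde | COc1cc(C=O)c(Br)c(Br)c1OC | intermediate
4 | trimethylsilylacetylene | C#C[Si](C)(C)C | starting material
5 | lithium trimethylsilylacetylide (not isolated) | [Li+].[C-]#C[Si](C)(C)C | intermediate
6 | rac-1-(2,3-dibromo-4,5-dimethoxyphenyl)-3-(trimethylsilyl)prop-2-yn-1-ol | OC(C#C[Si](C)(C)C)c1cc(OC)c(OC)c(Br)c1Br | intermediate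
7 | propargyl bromide | C#CCBr | starting material
8 | sodium alkoxide of 6 (not isolated) | [Na+].[O-]C(C#C[Si](C)(C)C)c1cc(OC)c(OC)c(Br)c1Br | intermediate
9 | rac-[3-(2,3-dibromo-4,5-dimethoxyphenyl)-3-(prop-2-yn-1-yloxy)prop-1-yn-1-yl]trimethylsilane | C#CCOC(C#C[Si](C)(C)C)c1cc(OC)c(OC)c(Br)c1Br | intermediate
10 | bis(pinacolatoboryl)acetylene | CC1(C)OB(C#CB2OC(C)(C)C(C)(C)O2)OC1(C)C | starting material
11 | rac-1-(2,3-dibromo-4,5-dimethoxyphenyl)-5,6-bis(pinacolatoboryl)-7-(trimethylsilyl)-1,3-dihydroisobenzofuran | C1OC(c2cc(OC)c(OC)c(Br)c2Br)c2c([Si](C)(C)C)c(B3OC(C)(C)C(C)(C)O3)c(B3OC(C)(C)C(C)(C)O3)cc12 | intermediate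
12 | rac-1-(2,3-dibromo-4,5-dimethoxyphenyl)-7-(trimethylsilyl)-1,3-dihydroisobenzofuran-5,6-diol | C1OC(c2cc(OC)c(OC)c(Br)c2Br)c2c([Si](C)(C)C)c(O)c(O)cc12 | intermediate
13 | rac-1-(2,3-dibromo-4,5-dimethoxyphenyl)-5,6-dimethoxy-7-(trimethylsilyl)-1,3-dihydroisobenzofuran | C1OC(c2cc(OC)c(OC)c(Br)c2Br)c2c([Si](C)(C)C)c(OC)c(OC)cc12 | intermediate
14 | rac-7-bromo-1-(2,3-dibromo-4,5-dimethoxyphenyl)-5,6-dimethoxy-1,3-dihydroisobenzofuran | C1OC(c2cc(OC)c(OC)c(Br)c2Br)c2c(Br)c(OC)c(OC)cc12 | intermediate
15 | [3-bromo-2-(2,3-dibromo-4,5-dimethoxybenzyl)-4,5-dimethoxyphenyl]methanol | COc1cc(CO)c(Cc2cc(OC)c(OC)c(Br)c2Br)c(Br)c1OC | intermediate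
16 | 3-bromo-5-(bromomethyl)-4-(2,3-dibromo-4,5-dihydroxybenzyl)benzene-1,2-diol | Oc1cc(CBr)c(Cc2cc(O)c(O)c(Br)c2Br)c(Br)c1O | intermediate
17 | 3-bromo-5-(bromomethyl)-4-(4,5-diacetoxy-2,3-dibromobenzyl)-1,2-phenylene diacetate | CC(=O)Oc1cc(CBr)c(Cc2cc(OC(C)=O)c(OC(C)=O)c(Br)c2Br)c(Br)c1OC(C)=O | intermediate
18 | bis[4,5-diacetoxy-3-bromo-2-(4,5-diacetoxy-2,3-dibromobenzyl)benzyl] ether | CC(=O)Oc1cc(Cc2c(COCc3cc(OC(C)=O)c(OC(C)=O)c(Br)c3Cc3cc(OC(C)=O)c(OC(C)=O)c(Br)c3Br)cc(OC(C)=O)c(OC(C)=O)c2Br)c(Br)c(Br)c1OC(C)=O | intermediate
19 | bis[3-bromo-2-(2,3-dibromo-4,5-dihydroxybenzyl)-4,5-dihydroxybenzyl] ether (achiral) | Oc1cc(Cc2c(COCc3cc(O)c(O)c(Br)c3Cc3cc(O)c(O)c(Br)c3Br)cc(O)c(O)c2Br)c(Br)c(Br)c1O | target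

## Step count

Total step count: 13. Longest linear sequence: 13 steps (1 to 19). Both halves of the ether are the same compound 17, so the union does not shorten the sequence.

## Steps most likely to fail

**Step 5.** The hindered diborylalkyne may fail to enter the silyl-substituted cobaltacycle. Diyne self-addition, or collapse of the metallacycle to an inert cyclobutadiene complex, could then take over.

The fallback sets out from 1 and 3 and comes back at 14. It takes ring B from the aromatic pool and makes the bond from B2 to the bridging carbon by carbonyl addition.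
- Compound 1 is O-methylated (MeI, K2CO3) to 3-bromo-4,5-dimethoxybenzaldehyde F1.
- NaBH4 reduction gives (3-bromo-4,5-dimethoxyphenyl)methanol F2.
- Iodination para to the C5 methoxy group (I2, AgO2CCF3, CHCl3) gives (3-bromo-2-iodo-4,5-dimethoxyphenyl)methanol F3.
- Two equivalents of i-PrMgCl·LiCl in THF at −40 °C deprotonate the alcohol and exchange iodine in preference to bromine. The arylmagnesium adds to aldehyde 3 to give rac-[2-bromo-6-(hydroxymethyl)-3,4-dimethoxyphenyl](2,3-dibromo-4,5-dimethoxyphenyl)methanol F4.
- Catalytic TsOH in toluene closes this diol, with loss of water, to phthalan 14.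

**Step 9.** Ionisation of the crowded, twisted benzhydryl ether may be sluggish. Forcing it may trigger a second ionisation at the primary benzylic oxygen, followed by over-reduction.

The fallback sets out from 14 and comes back at 15. It separates C–O cleavage from hydride delivery.
- Acylative ether cleavage with AcBr and catalytic ZnBr2 in CH2Cl2 at 0 °C puts the acetyl group on the primary oxygen, which can then no longer ionise, and bromide on the diaryl carbon. The product is rac-3-bromo-2-[bromo(2,3-dibromo-4,5-dimethoxyphenyl)methyl]-4,5-dimethoxybenzyl acetate F5.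
- The benzhydryl bromide is reduced under solvolytic conditions with NaBH4 in aqueous diglyme to 3-bromo-2-(2,3-dibromo-4,5-dimethoxybenzyl)-4,5-dimethoxybenzyl acetate F6.
- K2CO3 in MeOH releases alcohol 15.

**Step 12.** Displacement at the ortho-crowded benzylic carbon may be slow. The reaction could then stall after the first C–O bond, or acetyl groups could be lost on the basic oxide surface.

The fallback sets out from 17 and comes back at 18. It forms the ether by hydride reduction of an oxocarbenium ion instead of by substitution.
- Kornblum-type oxidation of 17 with 4-methylmorpholine N-oxide in MeCN over 4 Å MS gives 3-bromo-4-(4,5-diacetoxy-2,3-dibromobenzyl)-5-formyl-1,2-phenylene diacetate F7.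
- Reductive homo-etherification of this aldehyde with Et3SiH and catalytic BiBr3 in MeCN at rt joins two molecules to octaacetate 18.

## Further compounds

F1 | step 5 | 3-bromo-4,5-dimethoxybenzaldehyde | COc1cc(C=O)cc(Br)c1OC
F2 | step 5 | (3-bromo-4,5-dimethoxyphenyl)methanol | COc1cc(CO)cc(Br)c1OC
F3 | step 5 | (3-bromo-2-iodo-4,5-dimethoxyphenyl)methanol | COc1cc(CO)c(I)c(Br)c1OC
F4 | step 5 | rac-[2-bromo-6-(hydroxymethyl)-3,4-dimethoxyphenyl](2,3-dibromo-4,5-dimethoxyphenyl)methanol | COc1cc(CO)c(C(O)c2cc(OC)c(OC)c(Br)c2Br)c(Br)c1OC
F5 | step 9 | rac-3-bromo-2-[bromo(2,3-dibromo-4,5-dimethoxyphenyl)methyl]-4,5-dimethoxybenzyl acetate | COc1cc(COC(C)=O)c(C(Br)c2cc(OC)c(OC)c(Br)c2Br)c(Br)c1OC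
F6 | step 9 | 3-bromo-2-(2,3-dibromo-4,5-dimethoxybenzyl)-4,5-dimethoxybenzyl acetate | COc1cc(COC(C)=O)c(Cc2cc(OC)c(OC)c(Br)c2Br)c(Br)c1OC
F7 | step 12 | 3-bromo-4-(4,5-diacetoxy-2,3-dibromobenzyl)-5-formyl-1,2-phenylene diacetate | CC(=O)Oc1cc(C=O)c(Cc2cc(OC(C)=O)c(OC(C)=O)c(Br)c2Br)c(Br)c1OC(C)=O
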